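Shrink a substrate charge and a loss going as its square falls away from a loss going as its first power. So, at a fixed partner charge, a small substrate charge is where a partner route can show. A partner-free route shows in the midnight run, which loses 1.13 M of substrate by 45 min, more than its 1.00 M of coupling partner.

| setting | summer | midnight | spring | noon |
|---|---|---|---|---|
| substrate | 0.400 M | 1.20 M | 0.400 M | 0.200 M |
| coupling partner | 1.00 M | 1.00 M | 1.50 M | 3.00 M |
| time |  |  |  | 45 min |

| run | time / min | [substrate] / M |
|---|---|---|
| summer run | 1.8 | 0.332 |
| summer run | 4.0 | 0.248 |
| summer run | 9.0 | 0.171 |
| summer run | 20 | 0.093 |
| summer run | 45 | 0.054 |
| midnight run | 1.8 | 0.779 |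
| midnight run | 4.0 | 0.540 |
| midnight run | 9.0 | 0.303 |
| midnight run | 20 | 0.142 |
| midnight run | 45 | 0.071 |
| spring run | 1.8 | 0.322 |
| spring run | 4.0 | 0.246 |
| spring run | 9.0 | 0.173 |
| spring run | 20 | 0.082 |
| spring run | 45 | 0.030 |

(readings scatter by 0.006 M)

1. the power of [substrate] that the first rate follows, about the charge of the summer run; measure it at two percent of substrate made into product (one fixed amount of product, the same in the runs compared)
2. the power of [coupling partner] that the first rate follows, about the charge of the summer run; measure it at two percent of substrate made into product
3. substrate in the noon run at 45 min, as a share of the substrate charged

- Overall: substrate + coupling partner -> product.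
- Constant volume, constant temperature.
- Bound and free are read together.
- An order is taken over about fifteen percent of the charge, up and down.

Take the square loss as the base and reckon only the correction. Write the loss rate as c × substrate squared + b × substrate. Then, for each run at 20 min:

apparent constant = (reciprocal of substrate now − reciprocal of charge) / time ≈ c + b / (geometric mean of charge and substrate now)

Now turn the question round. With no partner route, b is nil, and the summer and midnight runs would give one apparent constant. They give 0.413 /M/min and 0.310 /M/min. The scatter on that gap is 0.0377 /M/min, so they stand 2.73 scatter widths apart.

Those two runs share a partner charge, so take one b for both: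

b, summer = 0.0370 /min
c = 0.221 /M/min
b, spring = 0.0478 /min

Call b the partner constant: the fraction of substrate per minute taken by the first-power route at a given partner charge, the usual pseudo-first-order constant. It is a reading, with a scatter of 0.0137 /min in the summer run.

I take the first rate as product formation, b × substrate, so my order in substrate is one. My order in partner is ln(ratio of b) / ln(ratio of partner) = 0.632. That gives 0.0741 /min for the noon run, and integrating both terms leaves 2.26%.

The forecast gives 1.75 in substrate, 0.25 in partner and 3.5% for the noon run: “I read the first rate as observed substrate loss”. That reading differs from mine.

The flask gives 1.0 in substrate, 0.65 in partner and 6.14% for the noon run, so the noon run keeps more substrate than my share or the forecast's. With 3.00 times the substrate charge, the midnight product rate is 3.0 times the summer one, both taken where the same amount of product has been made.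

    substrate + coupling partner ⇌ product + by-product (0.1038 /M/min, 0.03348 /M/min)
    2 coupling partner ⇌ idle reagent dimer, settled at all times (2.070 /M)
    2 substrate → homo dimer (0.1032 /M/min)

Use the reading of the partner constant as a rate. Times the summer charge it gives 0.0148 M/min, beside a product rate of 0.015 M/min in the summer run at the small fixed amount of product. Times the midnight charge it gives 0.0444 M/min, beside a product rate of 0.046 M/min in the midnight run at that same amount.

(The earlier runs and the new flask come from a simulation from invented constants; the scatter is artificial.)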